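**Strategy.** Atoms are numbered as in the briarane skeleton. Everything rests on disconnecting C8–C17 inside the γ-lactone ring (O–C19–C17–C8–C7) fused to the ten-membered ring: C8 is a tertiary carbinol β to the lactone carbonyl C19, an aldol retron whose tether is the C7 oxygen. The key step, a copper hydride reductive aldol cyclisation, converts a C7 acrylate/C8 ketone in one operation into the lactone, forming C8–C17 and both stereocentres and releasing the target itself. Its precursor is the complete 6/10-bicycle bearing all four acetates and the C6 chloride, built by Diels–Alder reaction, auxiliary aldol, chloroallenylzinc addition and enyne/ring-closing metathesis.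

Key step: step 19

Numbering remark: six-membered ring C1, C10–C14; ten-membered ring C1–C10; C15 = methyl on C1; C16 = methylene on C5; C17–C19 = lactone carbons; C20 = methylene on C11.

Assumption: the sense of induction of the salen–chromium catalyst with enal 1 is taken to be that established for 2-substituted acroleins, and the catalyst enantiomer is chosen so that adduct 3 has the configuration drawn.

**Route**

Step 1
Reactants: 1 (E)-4,4-dimethoxy-2-methylbut-2-enal; 2 (E)-3-(tert-butyldimethylsilyloxy)-N,N-dimethylbuta-1,3-dien-1-amine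
Product: 3 aminosilyloxy cyclohexene carbaldehyde (Diels–Alder adduct)
Conditions: (R,R)-(salen)CrSbF6 (5 mol %, trivalent chromium; salen = N,N′-bis(3,5-di-tert-butylsalicylidene)cyclohexane-1,2-diamine dianion), 4 Å MS, CH2Cl2, −40 → 0 °C
Reagents that add atoms: none
Why: Catalytic enantioselective Diels–Alder reaction of an aminosilyloxydiene with a 2-substituted enal, in which the CH2 terminus bonds to the β-carbon (C10) and the amino terminus to the α-carbon (C1), the E geometry of 1 fixes formyl trans to the dimethoxymethyl group (C1/C10), endo approach places NMe2 cis to CHO, and the catalyst selects the enal face (absolute configuration).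

Step 2
Reactants: 3 Diels–Alder adduct; 4 vinylmagnesium bromide
Product: 6 hydroxy enone, via bromomagnesium alkoxide 5 (not isolated)
Conditions: CH2=CHMgBr, THF, −78 °C; then HF·pyridine, MeCN, 0 °C
Reagents that add atoms: none
Why: Chelation-controlled Grignard addition (magnesium bridges the formyl oxygen and the C14 amino group, so vinyl enters past the C1 methyl group and sets C2 as in the target), followed by fluoride cleavage of the silyl enol ether and β-elimination of dimethylamine to the enone; the masked ketone and the acetal do not react with the Grignard reagent.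

Step 3
Reactants: 6 hydroxy enone
Product: 9 cross-conjugated dienone, via Mannich base 7 (not isolated), via trimethylammonium iodide 8 (not isolated)
Conditions: LiN(i-Pr)2 (2.3 equiv), THF, −78 °C; CH2=NMe2+ I−, −78 → 0 °C; then MeI, CH2Cl2, rt; NaHCO3 aq
Reagents that add atoms: Eschenmoser's salt (N,N-dimethylmethyleneiminium iodide), C[N+](C)=C.[I-]
Why: Kinetic deprotonation of the enone is possible only at the α′ carbon C11 (C1 is quaternary), so the Mannich reaction and Hofmann-type elimination of the quaternised amine (Eschenmoser methylenation) install C11=C20 regiospecifically; no stereocentre is formed.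

Step 4
Reactants: 9 cross-conjugated dienone
Product: 11 dihydroxy enone, via cyclic phenylboronate 10 (not isolated)
Conditions: PhB(OH)2 (1.5 equiv), i-Pr2NH (cat.), 4 Å MS, CH2Cl2, rt; then pinacol
Reagents that add atoms: phenylboronic acid, OB(O)c1ccccc1
Why: Boronic acid hemiester-directed intramolecular oxa-Michael addition, in which the boronate bound to the C2 hydroxyl delivers oxygen to C14 through a six-membered transition state, so the new C14–O bond is cis to the C2 carbon on C1 and the exocyclic enone (eight-membered mode) is not attacked; pinacol transesterification frees the diol.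

Step 5
Reactants: 11 dihydroxy enone
Product: 12 triol
Conditions: Et2BOMe, THF/MeOH (4:1), −78 °C; NaBH4; AcOH quench
Reagents that add atoms: none
Why: Narasaka–Prasad reduction, in which hydride attacks the boron chelate of the C14 hydroxyl and the C12 ketone axially to give the C12 alcohol cis (1,3-syn) to the C14 hydroxyl, the activated chelated carbonyl being reduced faster than the exocyclic enone undergoes conjugate reduction.

Step 6
Reactants: 12 triol
Product: 13 triacetate acetal
Conditions: Ac2O, pyridine, DMAP (cat.), CH2Cl2, rt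
Reagents that add atoms: acetic anhydride, CC(=O)OC(C)=O
Why: DMAP-catalysed acetylation of the three secondary alcohols installs the final C2, C12 and C14 acetates, which are compatible with every later step; no stereocentre is touched.

Step 7
Reactants: 13 triacetate acetal
Product: 14 triacetate aldehyde
Conditions: LiBF4, MeCN/H2O (50:1), rt
Reagents that add atoms: water, O
Why: Mild lithium-assisted acetal hydrolysis unmasks the C9 aldehyde under conditions that leave the allylic acetates alone and should neither epimerise C10 nor move the C11=C20 double bond into conjugation.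

Step 8
Reactants: 15 2-(tert-butyldimethylsilyloxy)acetic acid; 16 (R)-4-benzyl-1,3-thiazolidine-2-thione
Product: 17 N-(silyloxyacetyl)thiazolidinethione
Conditions: DCC, DMAP (cat.), CH2Cl2, 0 °C → rt
Reagents that add atoms: none
Why: Carbodiimide (Steglich-type) N-acylation of the thiazolidinethione gives the chiral glycolate equivalent; the auxiliary stereocentre is not involved.

Step 9
Reactants: 14 triacetate aldehyde; 17 N-(silyloxyacetyl)thiazolidinethione
Product: 18 syn aldol adduct
Conditions: TiCl4, i-Pr2NEt, N-methyl-2-pyrrolidinone, CH2Cl2, −78 °C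
Reagents that add atoms: none
Why: Titanium enolate aldol addition of an N-acylthiazolidinethione, in which the Z-enolate reacts through a closed Zimmerman–Traxler transition state on the face opposite the benzyl group, setting C9 as in the target (auxiliary control) and the disposable C8 silyloxy centre syn to it.

Step 10
Reactants: 18 syn aldol adduct
Product: 19 tetraacetate thioimide
Conditions: AcCl, pyridine, CH2Cl2, 0 °C
Reagents that add atoms: acetyl chloride, CC(=O)Cl
Why: Acetylation of the C9 hydroxyl with acetyl chloride and pyridine, without an acyl-transfer catalyst that could attack the activated thioimide, fixes the last acetate with retention.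

Step 11
Reactants: 19 tetraacetate thioimide
Product: 20 C7 aldehyde
Conditions: i-Bu2AlH (1.3 equiv), CH2Cl2, −78 °C
Reagents that add atoms: none
Why: N-Acylthiazolidinethiones are reduced by i-Bu2AlH at −78 °C directly to aldehydes through a stable tetrahedral aluminate and much faster than hindered secondary acetates (chemoselective partial reduction), releasing the auxiliary.

Step 12
Reactants: 20 C7 aldehyde; 21 3-chloro-1-(trimethylsilyl)prop-1-yne
Product: 23 silylalkynyl chlorohydrin, via chloroallenylzinc bromide 22 (not isolated)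
Conditions: 21, ZnBr2, n-BuLi, THF, −90 → −78 °C; then 20, −78 °C; NH4Cl aq
Reagents that add atoms: none
Why: Addition of the chlorine-substituted allenylzinc (propargylic zinc carbenoid) through a chair-like SE2′ transition state gives the anti chlorohydrin (C6 chloride anti to C7 hydroxyl), while the non-chelating α-silyloxy group imposes Felkin–Anh control, so the C7 hydroxyl is anti to the C8 silyloxy group and configured as in the target.

Step 13
Reactants: 23 silylalkynyl chlorohydrin
Product: 24 terminal alkyne chlorohydrin
Conditions: Bu4NF/AcOH (1:1), THF, −20 → 0 °C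
Reagents that add atoms: none
Why: Acetic-acid-buffered fluoride cleaves the alkynyl C–Si bond much faster than the secondary silyl ether and without forming the alkoxide that would close the chlorohydrin to an epoxide (protodesilylation).

Step 14
Reactants: 24 terminal alkyne chlorohydrin
Product: 25 triene chlorohydrin
Conditions: second-generation Grubbs catalyst [RuCl2(=CHPh)(PCy3)(H2IMes)] (5 mol %), ethylene (1 atm), CH2Cl2, rt
Reagents that add atoms: ethene, C=C
Why: Ruthenium-carbene enyne cross-metathesis of the terminal alkyne with ethylene gives the 2-substituted 1,3-diene regiospecifically, creating the C5=C16 methylene and a terminal vinyl group on C4, while the 1,1-disubstituted C11=C20 alkene is inert; no stereocentre is touched.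

Step 15
Reactants: 25 triene chlorohydrin
Product: 26 ten-membered ring chlorohydrin
Conditions: second-generation Hoveyda–Grubbs catalyst [RuCl2(=CH-C6H4-2-O-i-Pr)(H2IMes)] (10 mol %), toluene (1 mM), 80 °C, argon sparge
Reagents that add atoms: none
Why: Ring-closing metathesis between the C2 vinyl group and the terminal alkene of the diene closes the ten-membered ring with loss of ethylene, the ring size and the trans-fused six-membered ring allowing only the Z geometry at C3=C4, and ruthenium carbenes tolerate the allylic chloride, free hydroxyl and esters.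

Step 16
Reactants: 26 ten-membered ring chlorohydrin
Product: 27 C7 acrylate
Conditions: CH2=CHCOCl, i-Pr2NEt, DMAP (cat.), CH2Cl2, −20 °C
Reagents that add atoms: acryloyl chloride, C=CC(=O)Cl
Why: Base-mediated esterification of the C7 hydroxyl places the three-carbon unit C17–C19 on O7 only after metathesis, so the acrylate cannot interfere with ring closure; the amine is too weak a base to close the chlorohydrin.

Step 17
Reactants: 27 C7 acrylate
Product: 28 C8 alcohol
Conditions: HF·pyridine, pyridine, THF, 0 °C → rt
Reagents that add atoms: none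
Why: HF·pyridine removes the only silyl ether under mildly acidic conditions that should not promote migration of the neighbouring acyl groups (desilylation).

Step 18
Reactants: 28 C8 alcohol
Product: 29 C8 ketone (keto acrylate)
Conditions: Dess–Martin periodinane, NaHCO3, CH2Cl2, 0 °C
Reagents that add atoms: none
Why: Buffered Dess–Martin oxidation converts the C8 carbinol, whose configuration has served its purpose, into the ketone without epimerising the flanking acyloxy centres or eliminating HCl.

Step 19
Reactants: 29 C8 ketone (keto acrylate)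
Product: 32 CNP0164748.1 (target), via copper enolate 30 (not isolated), via copper aldolate 31 (not isolated)
Conditions: [(Ph3P)CuH]6 (0.4 equiv), toluene/THF, −40 → 0 °C; then NH4Cl aq
Reagents that add atoms: none
Why: Copper hydride transfers hydride to the β-carbon of the s-cis acrylate (the future C18 methyl), giving the (Z)-copper enolate 30 at C17, which adds to the adjacent C8 ketone to give aldolate 31, protonated on work-up. The closest known reaction type is the copper hydride reductive aldol cyclisation of keto acrylates to β-hydroxy lactones. The five-membered ring O–C19–C17–C8–C7 closes in a formally 5-(enolendo)-exo-trig mode, made feasible by the metal-bridged aldol transition state. C8 is controlled by the ring, because the enolate tethered to O7 can only reach the ketone face that gives the trans-fused lactone (cis fusion would force the C6–C7–C8–C9 torsion of the ten-membered ring towards eclipse), and C17 is controlled by the Z-enolate geometry in the closed transition state, which places the methyl group cis to the new hydroxyl. The step needs base-free, site-specific enolate formation, since a base would enolise the C8 ketone towards C7 and expel the C6 chloride; conjugate reduction of the acrylate should be faster than attack of copper hydride on the ketone, the allylic chloride, the diene or the four acetates, and the aldol is intramolecular.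

**Compound list**

1 | (E)-4,4-dimethoxy-2-methylbut-2-enal | O=C/C(C)=C/C(OC)OC | starting material
2 | (E)-3-(tert-butyldimethylsilyloxy)-N,N-dimethylbuta-1,3-dien-1-amine | CN(C)/C=C/C(=C)O[Si](C)(C)C(C)(C)C | starting material
3 | 4-(tert-butyldimethylsilyloxy)-2-(dimethylamino)-6-(dimethoxymethyl)-1-methylcyclohex-3-ene-1-carbaldehyde; formyl cis to NMe2 and trans to CH(OMe)2; ring C1 and C6 are C1 and C10 of 32, configured as there | C1[C@H](C(OC)OC)[C@](C=O)(C)[C@@H](N(C)C)C=C1O[Si](C)(C)C(C)(C)C | intermediate
4 | vinylmagnesium bromide | C=C[Mg]Br | starting material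
5 | bromomagnesium alkoxide of the C2 vinyl carbinol derived from 3 (C2 as in 32) | C1[C@H](C(OC)OC)[C@]([C@@H](O[Mg]Br)C=C)(C)[C@@H](N(C)C)C=C1O[Si](C)(C)C(C)(C)C | intermediate
6 | 5-(dimethoxymethyl)-4-(1-hydroxyprop-2-en-1-yl)-4-methylcyclohex-2-en-1-one; ring C4, ring C5 and the carbinol carbon are C1, C10 and C2 of 32, configured as there | C1[C@H](C(OC)OC)[C@]([C@@H](O)C=C)(C)C=CC1=O | intermediate
7 | 6-[(dimethylamino)methyl] derivative of 6 (Mannich base, C11 epimers) | CN(C)CC1[C@H](C(OC)OC)[C@]([C@@H](O)C=C)(C)C=CC1=O | intermediate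
8 | trimethylammonium iodide of 7 | C[N+](C)(C)CC1[C@H](C(OC)OC)[C@]([C@@H](O)C=C)(C)C=CC1=O.[I-] | intermediate
9 | 5-(dimethoxymethyl)-4-(1-hydroxyprop-2-en-1-yl)-4-methyl-6-methylidenecyclohex-2-en-1-one (C11=C20 installed) | C=C1[C@H](C(OC)OC)[C@]([C@@H](O)C=C)(C)C=CC1=O | intermediate
10 | cyclic phenylboronate bridging O2 and O14 (2-phenyl-1,3,2-dioxaborinane cis-fused at C1–C14), C12 ketone | C=C1[C@H](C(OC)OC)[C@@]2(C)[C@H](C=C)OB(c3ccccc3)O[C@H]2CC1=O | intermediate
11 | 5-(dimethoxymethyl)-3-hydroxy-4-(1-hydroxyprop-2-en-1-yl)-4-methyl-6-methylidenecyclohexan-1-one; C14 hydroxyl cis to the C2 carbon | C=C1[C@H](C(OC)OC)[C@]([C@@H](O)C=C)(C)[C@@H](O)CC1=O | intermediate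
12 | corresponding 2,12,14-triol (C12 and C14 hydroxyls cis; C1, C2, C10, C12, C14 as in 32), C9 dimethyl acetal | C=C1[C@H](C(OC)OC)[C@]([C@@H](O)C=C)(C)[C@@H](O)C[C@H]1O | intermediate
13 | 2,12,14-triacetate of 12 | C=C1[C@H](C(OC)OC)[C@]([C@@H](OC(C)=O)C=C)(C)[C@@H](OC(C)=O)C[C@H]1OC(C)=O | intermediate
14 | 2,12,14-triacetoxy C9 aldehyde (ring A with C2 vinyl carbinol acetate and C10 formyl group) | C=C1[C@H](C=O)[C@]([C@@H](OC(C)=O)C=C)(C)[C@@H](OC(C)=O)C[C@H]1OC(C)=O | intermediate
15 | 2-(tert-butyldimethylsilyloxy)acetic acid | OC(=O)CO[Si](C)(C)C(C)(C)C | starting material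
16 | (R)-4-benzyl-1,3-thiazolidine-2-thione | S=C1N[C@H](Cc2ccccc2)CS1 | starting material
17 | (R)-4-benzyl-3-[2-(tert-butyldimethylsilyloxy)acetyl]-1,3-thiazolidine-2-thione | O=C(CO[Si](C)(C)C(C)(C)C)N1[C@H](Cc2ccccc2)CSC1=S | intermediate
18 | aldol adduct: C9 hydroxyl as in 32, C8 silyloxy group syn to it, C7 as the thioimide carbonyl | C=C1[C@H]([C@H](O)[C@@H](O[Si](C)(C)C(C)(C)C)C(=O)N2[C@H](Cc3ccccc3)CSC2=S)[C@]([C@@H](OC(C)=O)C=C)(C)[C@@H](OC(C)=O)C[C@H]1OC(C)=O | intermediate
19 | C9 acetate of 18 (2,9,12,14-tetraacetate) | C=C1[C@H]([C@H](OC(C)=O)[C@@H](O[Si](C)(C)C(C)(C)C)C(=O)N2[C@H](Cc3ccccc3)CSC2=S)[C@]([C@@H](OC(C)=O)C=C)(C)[C@@H](OC(C)=O)C[C@H]1OC(C)=O | intermediate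
20 | C7 aldehyde with C8 silyloxy and 2,9,12,14-tetraacetate | C=C1[C@H]([C@H](OC(C)=O)[C@@H](O[Si](C)(C)C(C)(C)C)C=O)[C@]([C@@H](OC(C)=O)C=C)(C)[C@@H](OC(C)=O)C[C@H]1OC(C)=O | intermediate
21 | 3-chloro-1-(trimethylsilyl)prop-1-yne | C[Si](C)(C)C#CCCl | starting material
22 | 3-chloro-1-(trimethylsilyl)propa-1,2-dienylzinc bromide | C[Si](C)(C)C(=C=CCl)[Zn]Br | intermediate
23 | anti chlorohydrin: C7 hydroxyl and C6 chloride as in 32, C5≡C4 alkyne capped by SiMe3 | C=C1[C@H]([C@H](OC(C)=O)[C@@H](O[Si](C)(C)C(C)(C)C)[C@@H](O)[C@@H](Cl)C#C[Si](C)(C)C)[C@]([C@@H](OC(C)=O)C=C)(C)[C@@H](OC(C)=O)C[C@H]1OC(C)=O | intermediate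
24 | terminal alkyne analogue of 23 | C=C1[C@H]([C@H](OC(C)=O)[C@@H](O[Si](C)(C)C(C)(C)C)[C@@H](O)[C@@H](Cl)C#C)[C@]([C@@H](OC(C)=O)C=C)(C)[C@@H](OC(C)=O)C[C@H]1OC(C)=O | intermediate
25 | triene: C5(=C16H2)–C4H=CH2 diene in place of the alkyne of 24 | C=C1[C@H]([C@H](OC(C)=O)[C@@H](O[Si](C)(C)C(C)(C)C)[C@@H](O)[C@@H](Cl)C(=C)C=C)[C@]([C@@H](OC(C)=O)C=C)(C)[C@@H](OC(C)=O)C[C@H]1OC(C)=O | intermediate
26 | 6/10-bicycle with (3Z)-alkene, C7 hydroxyl, C8 silyloxy, C6 chloride and 2,9,12,14-tetraacetate | C=C1[C@@H]2[C@H](OC(C)=O)[C@@H](O[Si](C)(C)C(C)(C)C)[C@@H](O)[C@@H](Cl)C(=C)/C=C\[C@H](OC(C)=O)[C@@]2(C)[C@@H](OC(C)=O)C[C@H]1OC(C)=O | intermediate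
27 | C7 acrylate of 26 | C=C1[C@@H]2[C@H](OC(C)=O)[C@@H](O[Si](C)(C)C(C)(C)C)[C@@H](OC(=O)C=C)[C@@H](Cl)C(=C)/C=C\[C@H](OC(C)=O)[C@@]2(C)[C@@H](OC(C)=O)C[C@H]1OC(C)=O | intermediate
28 | C8 alcohol (desilylated 27) | C=C1[C@@H]2[C@H](OC(C)=O)[C@@H](O)[C@@H](OC(=O)C=C)[C@@H](Cl)C(=C)/C=C\[C@H](OC(C)=O)[C@@]2(C)[C@@H](OC(C)=O)C[C@H]1OC(C)=O | intermediate
29 | C8 ketone with C7 acrylate | C=C1[C@@H]2[C@H](OC(C)=O)C(=O)[C@@H](OC(=O)C=C)[C@@H](Cl)C(=C)/C=C\[C@H](OC(C)=O)[C@@]2(C)[C@@H](OC(C)=O)C[C@H]1OC(C)=O | intermediate
30 | (Z)-copper enolate of the C7 propanoate (phosphine ligands omitted) | C=C1[C@@H]2[C@H](OC(C)=O)C(=O)[C@@H](O/C(O[Cu])=C/C)[C@@H](Cl)C(=C)/C=C\[C@H](OC(C)=O)[C@@]2(C)[C@@H](OC(C)=O)C[C@H]1OC(C)=O | intermediate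
31 | copper C8 alkoxide of the lactone (aldolate; phosphine ligands omitted) | C=C1[C@@H]2[C@H](OC(C)=O)[C@]3(O[Cu])[C@@H](C)C(=O)O[C@H]3[C@@H](Cl)C(=C)/C=C\[C@H](OC(C)=O)[C@@]2(C)[C@@H](OC(C)=O)C[C@H]1OC(C)=O | intermediate
32 | CNP0164748.1: (1R,2S,3Z,6S,7R,8R,9S,10S,12R,14S,17R)-2,9,12,14-tetraacetoxy-6-chloro-8-hydroxybriara-3,5(16),11(20)-trien-18,7-olide | C=C1[C@@H]2[C@H](OC(C)=O)[C@]3(O)[C@@H](C)C(=O)O[C@H]3[C@@H](Cl)C(=C)/C=C\[C@H](OC(C)=O)[C@@]2(C)[C@@H](OC(C)=O)C[C@H]1OC(C)=O | target

**Step count**

Total step count: 19. Longest linear sequence: 18 steps (steps 1–7 and 9–19; step 8 is a one-step side branch).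

**Steps most likely to fail, with fallbacks**

Step 19 (key step). What may go wrong: hydride delivery to the C8 ketone or reductive loss of the allylic chloride before the enolate is formed, or low facial control at C17. Fallback, a samarium-mediated intramolecular Reformatsky reaction, sets out from 26 and comes back at 32. Chlorohydrin 26 is acylated with 2-bromopropanoyl bromide (pyridine, CH2Cl2, −20 °C) to the 2-bromopropanoate F1. HF·pyridine gives the C8 alcohol F2, and Dess–Martin oxidation gives the keto bromo ester F3. SmI2 (2.2 equiv, THF, −78 °C) reduces the C–Br bond faster than any other group, and the samarium enolate formed at C17 closes the lactone onto the C8 ketone under the same ring control to give 32.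

Step 15. What may go wrong: oligomerisation, engagement of the internal alkene of the diene, or a stable vinylcarbene that fails to close the ten-membered ring. Fallback, a ring-closing enyne metathesis, sets out from 24 and comes back at 26. Alkyne 24 is treated directly with the second-generation Grubbs catalyst at high dilution without ethylene (toluene, 80 °C). The carbene formed at the C2 vinyl group adds to the terminal alkyne carbon C4 (endo mode), and the ring vinylcarbene at C5 is released by methylene transfer from the next substrate molecule, which forms C3=C4 and C5=C16 in one operation. This fallback makes no compound outside the list (entry F0).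

Step 4. What may go wrong: sluggish conjugate addition at the hindered C14 next to the quaternary C1, or amine-induced oligomerisation of the exocyclic enone. Fallback, which brings the C14 oxygen in with the diene, sets out from 1 and comes back at 11. Enal 1 is combined with (E)-1,3-bis(trimethylsilyloxy)buta-1,3-diene under a chiral oxazaborolidinium triflimide catalyst to give the bis-silyl cycloadduct F4, in which the endo rule places the C14 oxygen cis to the formyl group. Citric acid in MeOH gives the β-hydroxy keto aldehyde F5. Nozaki–Hiyama–Kishi vinylation (vinyl iodide, CrCl2, cat. NiCl2, DMSO), selective for the aldehyde and guided by the chromium C14 alkoxide, gives the diol ketone F6. With LiN(i-Pr)2 (3.3 equiv) the C14 alkoxide directs enolisation to C11; Eschenmoser's salt gives the Mannich base F7, MeI the ammonium iodide F8, and NaHCO3 eliminates to 11.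

Further compounds
F1 | step 19 | C7 2-bromopropanoate of 26 (C17 epimers) | C=C1[C@@H]2[C@H](OC(C)=O)[C@@H](O[Si](C)(C)C(C)(C)C)[C@@H](OC(=O)C(C)Br)[C@@H](Cl)C(=C)/C=C\[C@H](OC(C)=O)[C@@]2(C)[C@@H](OC(C)=O)C[C@H]1OC(C)=O
F2 | step 19 | C8 alcohol of F1 | C=C1[C@@H]2[C@H](OC(C)=O)[C@@H](O)[C@@H](OC(=O)C(C)Br)[C@@H](Cl)C(=C)/C=C\[C@H](OC(C)=O)[C@@]2(C)[C@@H](OC(C)=O)C[C@H]1OC(C)=O
F3 | step 19 | C8 ketone with C7 2-bromopropanoate | C=C1[C@@H]2[C@H](OC(C)=O)C(=O)[C@@H](OC(=O)C(C)Br)[C@@H](Cl)C(=C)/C=C\[C@H](OC(C)=O)[C@@]2(C)[C@@H](OC(C)=O)C[C@H]1OC(C)=O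
F0 | step 15 | none | none
F4 | step 4 | 6-(dimethoxymethyl)-1-methyl-2,4-bis(trimethylsilyloxy)cyclohex-3-ene-1-carbaldehyde (silyloxy at C14 cis to formyl) | C1[C@H](C(OC)OC)[C@](C=O)(C)[C@@H](O[Si](C)(C)C)C=C1O[Si](C)(C)C
F5 | step 4 | 6-(dimethoxymethyl)-2-hydroxy-1-methyl-4-oxocyclohexane-1-carbaldehyde | C1[C@H](C(OC)OC)[C@](C=O)(C)[C@@H](O)CC1=O
F6 | step 4 | 5-(dimethoxymethyl)-3-hydroxy-4-(1-hydroxyprop-2-en-1-yl)-4-methylcyclohexan-1-one | C1[C@H](C(OC)OC)[C@]([C@@H](O)C=C)(C)[C@@H](O)CC1=O
F7 | step 4 | 6-[(dimethylamino)methyl] derivative of F6 (C11 epimers) | CN(C)CC1[C@H](C(OC)OC)[C@]([C@@H](O)C=C)(C)[C@@H](O)CC1=O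
F8 | step 4 | trimethylammonium iodide of F7 | C[N+](C)(C)CC1[C@H](C(OC)OC)[C@]([C@@H](O)C=C)(C)[C@@H](O)CC1=O.[I-]
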